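(Its constants are made up; the flask was simulated.)

A small charge of solid electrophile, 0.10 M and so less than the 0.110 M of nucleophile, makes it the limiting reagent, but each coupling sets free one acid that can take a nucleophile away.

solid electrophile 0.10 M; nucleophile 0.110 M; time 10 d

    acid set free + scavenger → scavenged by-product (k1 = 0.0069 M⁻¹ s⁻¹)
    nucleophile + acid set free ⇌ protonated nucleophile, settled at all times (K2 = 1400 M⁻¹)
    solid electrophile ⇌ electrophile, rate k3*(cs3 - [electrophile]) while solid is left; crystals form when [electrophile] > cs3 (cs3 = 0.073 M, k3 = 5.1 × 10⁻⁶ s⁻¹)
    electrophile + acid set free ⇌ idle adduct, settled at all times (K4 = 3.3 M⁻¹)
    electrophile + nucleophile → acid set free + target (k5 = 6.1 × 10⁻⁴ M⁻¹ s⁻¹)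

- amounts and yields of acid set free count idle adduct too
- given per volume of solution although it is solid: solid electrophile
- the amount of scavenger is what is sought; it is there from the start
- at the start none of the solid electrophile is in solution
- what has only dissolved of solid electrophile counts as not reacted
- run time (flask): 10 d

- the concentration of scavenger at which the part of the solid electrophile that has reacted (what has only dissolved counts as not reacted) at 10 d is just 90%, in M

Write S for the scavenger charge. My view is a wall. The equilibrium constant of step 2 times the nucleophile charge is 154, far more than one, so I let every unscavenged acid hold one nucleophile. At 90.0% the couplings have made 0.0900 M of acid and left 0.0200 M of nucleophile. The balance charge S*, the scavenger at which the unscavenged acid just equals the nucleophile left at the part wanted, is twice the acid made minus the nucleophile charged: 0.0700 M. Dissolving is no obstacle to this: at its fastest rate, k3 times cs3, the charge is in solution after 3.11 d, less than the 10 d of the run. So I commit to S*.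

The forecast disputes the wall and says less scavenger will do: 0.057 M. It grants that “acid binds it strongly”, yet it lets the acid overshoot the nucleophile left and keeps some nucleophile free to react.

The simulation gives 0.0574 M, the forecast's side. This flask stands 0.0126 M below S*, and in my balance that much acid, idle adduct counted, stays over at 90.0%, so free nucleophile is about 0.001135 M, which gives the electrophile a half-life by coupling of about 11.6 d. The run reads 12 d at 10.0 d, so for this flask the wall is a fair picture on times well under that, and 10 d is not such a time. With a quarter more scavenger, 0.0717 M, the charge stands above S*, and that flask reaches 93.8%.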